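**Plan**
- Retrosynthesis: the two phenolic O–Si bonds are cut first, then the C3–carbinol carbon bond (aldol with vanillin, carbinol configuration corrected through the ketone). The lactone O1–C5 bond is then traced back to a C–C bond of a cyclobutanone, and the two ring bonds of that cyclobutanone to a ketene [2+2] on the allyl group of eugenol.
- Forward: the four-membered ring is built first, it is expanded to the γ-lactone by oxygen insertion, and the vanillyl carbinol side chain is joined at C3 last.
- Enabling feature: C4 and the O1–C5 bond of the lactone correspond to C3 and the C1–C2 bond of a 3-(arylmethyl)cyclobutanone. This ketone has a mirror plane through C1 and C3, so its two α-CH2 groups (C2, C4) are enantiotopic, and oxygen insertion next to one of them creates the C4 stereocentre.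
- Stereochemistry: C4 (R) from the catalyst-controlled Baeyer–Villiger step; C3 (S) from aldol addition trans to the C4 arylmethyl group; the carbinol (S) from chelation-controlled Zn(BH4)2 reduction of the β-keto lactone.

Key step: step 4

Assumption: the (S)-configured phosphoric acid is taken to favour migration of the CH2 group that leads to the (R)-lactone; if the sense is the opposite, the (R)-acid is used with no other change.

Step 1
Reactants: 1 eugenol (4-allyl-2-methoxyphenol)
Product: 2 (4-allyl-2-methoxyphenoxy)triisopropylsilane
Conditions: TIPSCl, imidazole, DMF, rt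
Reagents that add atoms: triisopropylsilyl chloride, CC(C)[Si](Cl)(C(C)C)C(C)C
Why: Imidazole-promoted O-silylation of the phenol (silyl ether formation) masks the acidic OH before the zinc, enolate and hydride steps; no stereocentre is involved.

Step 2
Reactants: 2 (4-allyl-2-methoxyphenoxy)triisopropylsilane; 3 trichloroacetyl chloride
Product: 5 2,2-dichloro-3-[3-methoxy-4-(triisopropylsilyloxy)benzyl]cyclobutan-1-one (racemic), via dichloroketene 4 (not isolated)
Conditions: Zn–Cu couple, POCl3, Et2O, 0 °C to rt, slow addition of 3
Reagents that add atoms: none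
Why: Zinc dechlorinates 3 to dichloroketene, which adds to the terminal alkene in a thermal ketene–alkene [2+2] cycloaddition with its carbonyl carbon bonding to the terminal CH2, so the 2,2-dichloro-3-substituted cyclobutanone results; its C3 stereocentre forms as a racemate and loses its chirality in the next step.

Step 3
Reactants: 5 2,2-dichloro-3-[3-methoxy-4-(triisopropylsilyloxy)benzyl]cyclobutan-1-one
Product: 6 3-[3-methoxy-4-(triisopropylsilyloxy)benzyl]cyclobutan-1-one
Conditions: Zn dust, AcOH, rt
Reagents that add atoms: none
Why: Reductive dechlorination of the α,α-dichloro ketone by zinc in acetic acid (zinc enolate, then protonation, twice) leaves the aryl silyl ether intact and gives the achiral ketone with a mirror plane through C1 and C3.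

Step 4
Reactants: 6 3-[3-methoxy-4-(triisopropylsilyloxy)benzyl]cyclobutan-1-one
Product: 8 (R)-4-[3-methoxy-4-(triisopropylsilyloxy)benzyl]dihydrofuran-2(3H)-one, via Criegee adduct 7 (not isolated)
Conditions: (S)-3,3′-di(pyren-1-yl)-H8-BINOL hydrogen phosphate (10 mol %), 30% aq. H2O2 (1.5 equiv), CHCl3, −40 °C
Reagents that add atoms: hydrogen peroxide, OO
Why: The chiral phosphoric acid activates the strained carbonyl of 6 toward addition of H2O2 to give the Criegee adduct 7 and then, hydrogen-bonded through P=O and P–OH to the hemiketal and peroxide O–H groups, promotes the 1,2-shift of one α-CH2 from C1 to the proximal peroxide oxygen with loss of water. The closest known reaction type is the chiral Brønsted acid-catalysed desymmetrising Baeyer–Villiger oxidation of 3-substituted cyclobutanones with aqueous H2O2. The γ-lactone does not arise by a cyclisation but by ring expansion of the four-membered ring, oxygen being inserted into the C1–C2 bond in a concerted migration with retention at the migrating carbon, which forms the lactone O1–C5 bond. The only new stereocentre, C4 of the lactone (C3 of 6), is fixed by which of the two enantiotopic CH2 groups migrates, and the 3,3′-aryl pocket of the catalyst should hold 7 so that only one of the two C–C bonds lies antiperiplanar to the O–O bond. The step needs enantiotopic-group selectivity, which rests on the catalyst, and chemoselectivity over the electron-rich arene and the silyl ether, which rests on the ring strain that lets the cyclobutanone react at −40 °C; regioselectivity is no issue because the two migrating carbons are constitutionally identical.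

Step 5
Reactants: 9 vanillin
Product: 10 3-methoxy-4-(triisopropylsilyloxy)benzaldehyde
Conditions: TIPSCl, imidazole, DMF, rt
Reagents that add atoms: triisopropylsilyl chloride, CC(C)[Si](Cl)(C(C)C)C(C)C
Why: Imidazole-promoted O-silylation gives the same phenol protection as in the lactone partner, so that one fluoride treatment can free both phenols at the end.

Step 6
Reactants: 8 (R)-4-[3-methoxy-4-(triisopropylsilyloxy)benzyl]dihydrofuran-2(3H)-one; 10 3-methoxy-4-(triisopropylsilyloxy)benzaldehyde
Product: 12 (3S,4R)-3-{hydroxy[3-methoxy-4-(triisopropylsilyloxy)phenyl]methyl}-4-[3-methoxy-4-(triisopropylsilyloxy)benzyl]dihydrofuran-2(3H)-one (both carbinol epimers), via lithium lactone enolate 11 (not isolated)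
Conditions: LiN(i-Pr)2 (LDA), THF, −78 °C; then 10, −78 °C; AcOH quench at −78 °C
Reagents that add atoms: none
Why: Kinetic deprotonation at C3 and aldol addition of the lithium enolate through a Zimmerman–Traxler transition state on the enolate face anti to the C4 arylmethyl group should set C3 as S (3,4-trans), while the carbinol carbon is expected as a mixture of epimers that is carried on together.

Step 7
Reactants: 12 (3S,4R)-3-{hydroxy[3-methoxy-4-(triisopropylsilyloxy)phenyl]methyl}-4-[3-methoxy-4-(triisopropylsilyloxy)benzyl]dihydrofuran-2(3H)-one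
Product: 13 (3S,4R)-3-[3-methoxy-4-(triisopropylsilyloxy)benzoyl]-4-[3-methoxy-4-(triisopropylsilyloxy)benzyl]dihydrofuran-2(3H)-one
Conditions: Dess–Martin periodinane, CH2Cl2, 0 °C to rt
Reagents that add atoms: none
Why: Dess–Martin oxidation of the secondary benzylic alcohol merges both carbinol epimers into one β-keto lactone, in which C3 keeps, or by enolisation returns to, the favoured trans arrangement to C4.

Step 8
Reactants: 13 (3S,4R)-3-[3-methoxy-4-(triisopropylsilyloxy)benzoyl]-4-[3-methoxy-4-(triisopropylsilyloxy)benzyl]dihydrofuran-2(3H)-one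
Product: 14 (3S,4R)-3-{(S)-hydroxy[3-methoxy-4-(triisopropylsilyloxy)phenyl]methyl}-4-[3-methoxy-4-(triisopropylsilyloxy)benzyl]dihydrofuran-2(3H)-one
Conditions: Zn(BH4)2 (stock solution in Et2O), Et2O, −20 to 0 °C; then H2O
Reagents that add atoms: none
Why: Chelation-controlled reduction of an α-substituted β-keto ester: zinc bridges the lactone and ketone carbonyl oxygens and hydride reaches the ketone from the side of the C3–H, away from ring carbon C4, which should give the (S)-carbinol syn to C3.

Step 9
Reactants: 14 (3S,4R)-3-{(S)-hydroxy[3-methoxy-4-(triisopropylsilyloxy)phenyl]methyl}-4-[3-methoxy-4-(triisopropylsilyloxy)benzyl]dihydrofuran-2(3H)-one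
Product: 15 (3S,4R)-3-[(S)-hydroxy(4-hydroxy-3-methoxyphenyl)methyl]-4-(4-hydroxy-3-methoxybenzyl)dihydrofuran-2(3H)-one (CNP0288801.2)
Conditions: Bu4NF (TBAF), AcOH (1:1), THF, 0 °C
Reagents that add atoms: none
Why: Fluoride-mediated desilylation cleaves both aryl O–Si bonds, and the acetic acid buffer keeps phenoxide and alkoxide concentrations low so that retro-aldol cleavage and quinone-methide formation at the p-hydroxybenzylic carbinol should be avoided; the three stereocentres are not touched.

**Compound list**
1 | eugenol (4-allyl-2-methoxyphenol) | COc1cc(CC=C)ccc1O | starting material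
2 | (4-allyl-2-methoxyphenoxy)triisopropylsilane | COc1cc(CC=C)ccc1O[Si](C(C)C)(C(C)C)C(C)C | intermediate
3 | trichloroacetyl chloride | ClC(=O)C(Cl)(Cl)Cl | starting material
4 | dichloroketene | ClC(Cl)=C=O | intermediate
5 | 2,2-dichloro-3-[3-methoxy-4-(triisopropylsilyloxy)benzyl]cyclobutan-1-one (racemic) | COc1cc(CC2CC(=O)C2(Cl)Cl)ccc1O[Si](C(C)C)(C(C)C)C(C)C | intermediate
6 | 3-[3-methoxy-4-(triisopropylsilyloxy)benzyl]cyclobutan-1-one | COc1cc(CC2CC(=O)C2)ccc1O[Si](C(C)C)(C(C)C)C(C)C | intermediate
7 | 1-hydroperoxy-3-[3-methoxy-4-(triisopropylsilyloxy)benzyl]cyclobutan-1-ol (Criegee adduct) | COc1cc(CC2CC(O)(OO)C2)ccc1O[Si](C(C)C)(C(C)C)C(C)C | intermediate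
8 | (R)-4-[3-methoxy-4-(triisopropylsilyloxy)benzyl]dihydrofuran-2(3H)-one | COc1cc(C[C@H]2COC(=O)C2)ccc1O[Si](C(C)C)(C(C)C)C(C)C | intermediate
9 | vanillin | COc1cc(C=O)ccc1O | starting material
10 | 3-methoxy-4-(triisopropylsilyloxy)benzaldehyde | COc1cc(C=O)ccc1O[Si](C(C)C)(C(C)C)C(C)C | intermediate
11 | lithium enolate of lactone 8 | COc1cc(C[C@H]2COC(O[Li])=C2)ccc1O[Si](C(C)C)(C(C)C)C(C)C | intermediate
12 | (3S,4R)-3-{hydroxy[3-methoxy-4-(triisopropylsilyloxy)phenyl]methyl}-4-[3-methoxy-4-(triisopropylsilyloxy)benzyl]dihydrofuran-2(3H)-one (carbinol epimers) | COc1cc(C[C@H]2COC(=O)[C@@H]2C(O)c2ccc(O[Si](C(C)C)(C(C)C)C(C)C)c(OC)c2)ccc1O[Si](C(C)C)(C(C)C)C(C)C | intermediate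
13 | (3S,4R)-3-[3-methoxy-4-(triisopropylsilyloxy)benzoyl]-4-[3-methoxy-4-(triisopropylsilyloxy)benzyl]dihydrofuran-2(3H)-one | COc1cc(C[C@H]2COC(=O)[C@@H]2C(=O)c2ccc(O[Si](C(C)C)(C(C)C)C(C)C)c(OC)c2)ccc1O[Si](C(C)C)(C(C)C)C(C)C | intermediate
14 | (3S,4R)-3-{(S)-hydroxy[3-methoxy-4-(triisopropylsilyloxy)phenyl]methyl}-4-[3-methoxy-4-(triisopropylsilyloxy)benzyl]dihydrofuran-2(3H)-one | COc1cc(C[C@H]2COC(=O)[C@@H]2[C@H](O)c2ccc(O[Si](C(C)C)(C(C)C)C(C)C)c(OC)c2)ccc1O[Si](C(C)C)(C(C)C)C(C)C | intermediate
15 | (3S,4R)-3-[(S)-hydroxy(4-hydroxy-3-methoxyphenyl)methyl]-4-(4-hydroxy-3-methoxybenzyl)dihydrofuran-2(3H)-one | COc1cc(C[C@H]2COC(=O)[C@@H]2[C@H](O)c2ccc(O)c(OC)c2)ccc1O | target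

**Step count**
Total: 9 steps. Longest linear sequence: 8 steps (steps 1, 2, 3, 4, 6, 7, 8, 9 from eugenol); step 5 is the one-step side branch from vanillin.

**Steps most likely to fail**

Step 4. Discrimination between the two enantiotopic CH2 groups in the Criegee adduct may be incomplete for a 3-benzyl substituent, which sits one carbon further from the catalyst pocket than a 3-aryl group, so the lactone could form with insufficient enantiomeric excess. The fallback sets out from cyclobutanone 6 and uses a different desymmetrisation. Enantioselective deprotonation with lithium bis[(S)-1-phenylethyl]amide, LiN[CH(CH3)Ph]2 (or its antipode, whichever removes the proton leading to the R series), with Et3SiCl present in THF at −100 °C, would give the silyl enol ether (R)-triethyl({3-[3-methoxy-4-(triisopropylsilyloxy)benzyl]cyclobut-1-en-1-yl}oxy)silane F1. Ozonolysis with a titrated amount of O3 in CH2Cl2/MeOH at −78 °C would cleave the enol ether double bond to (R)-3-formyl-4-[3-methoxy-4-(triisopropylsilyloxy)phenyl]butanoic acid F2. This is reduced in the same flask with NaBH4, before the formyl-bearing centre can epimerise, to (R)-3-(hydroxymethyl)-4-[3-methoxy-4-(triisopropylsilyloxy)phenyl]butanoic acid F3. Acidification with dilute HCl closes the lactone, and the route is rejoined at lactone 8.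

Step 8. Chelate organisation may be incomplete on the twisted keto lactone, so hydride could reach both ketone faces and give the (R)-carbinol epimer as well. The fallback sets out from ketone 13 and replaces substrate control by catalyst control: Noyori transfer hydrogenation with RuCl[(S,S)-TsDPEN](p-cymene) in HCO2H/Et3N, which by the aryl-ketone model should deliver the (S)-carbinol whether or not a chelate forms. It returns to the route at 14, and no compound outside the list arises (F0). Any wrong epimer from either reduction can be returned to 13 by Dess–Martin oxidation.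

Step 9. Basic fluoride may trigger retro-aldol cleavage, or ionisation of the p-hydroxybenzylic carbinol through a quinone methide, with loss of the carbinol configuration or elimination. The fallback sets out from ketone 13 and reverses the order of the last two operations. Desilylation with Bu4NF/AcOH in THF at 0 °C, at a stage where no carbinol is present, would give (3S,4R)-3-(4-hydroxy-3-methoxybenzoyl)-4-(4-hydroxy-3-methoxybenzyl)dihydrofuran-2(3H)-one F4. Chelation-controlled reduction with excess Zn(BH4)2 in THF/Et2O (the free phenols consume part of the hydride) and a neutral aqueous work-up would then give the target, so the route is rejoined at 15.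

**Further compounds**
F1 | step 4 | (R)-triethyl({3-[3-methoxy-4-(triisopropylsilyloxy)benzyl]cyclobut-1-en-1-yl}oxy)silane | COc1cc(C[C@H]2C=C(O[Si](CC)(CC)CC)C2)ccc1O[Si](C(C)C)(C(C)C)C(C)C
F2 | step 4 | (R)-3-formyl-4-[3-methoxy-4-(triisopropylsilyloxy)phenyl]butanoic acid | COc1cc(C[C@H](CC(=O)O)C=O)ccc1O[Si](C(C)C)(C(C)C)C(C)C
F3 | step 4 | (R)-3-(hydroxymethyl)-4-[3-methoxy-4-(triisopropylsilyloxy)phenyl]butanoic acid | COc1cc(C[C@H](CC(=O)O)CO)ccc1O[Si](C(C)C)(C(C)C)C(C)C
F0 | step 8 | none | none
F4 | step 9 | (3S,4R)-3-(4-hydroxy-3-methoxybenzoyl)-4-(4-hydroxy-3-methoxybenzyl)dihydrofuran-2(3H)-one | COc1cc(C[C@H]2COC(=O)[C@@H]2C(=O)c2ccc(O)c(OC)c2)ccc1O
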